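**Strategy.** Ring atoms are numbered as in shikimate (C1 carries CO2Me, C2=CH, C3 OAc, C6 CH2). The cyclohexene ring is opened between C3 and C4: both carbons of this vicinal cis-dioxygenated pair are taken back to aldehydes. A samarium diiodide pinacol cyclization of the acyclic (E)-4-oxo-enoate dialdehyde 7 forms the C3–C4 bond, closes the six-membered ring and sets both carbinol centers in one operation, directed only by the C5 silyloxy stereocenter. The dialdehyde is assembled from three achiral components: an organocatalytic Michael addition fixes C5 and an olefination installs the C1=C2 enoate with C3 cis to C6. Regioselective orthoester opening and acylation with (R)-2-methylbutanoic acid finish the target.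

Key step: step 4

Remark: compounds 1, 2, 5 and 12 are taken as catalogue compounds, and aldehyde 1 is assumed to react through its (E)-enamine as simple alkyl aldehydes do.

Step 1
Reactants: 1 (tert-butyldimethylsilyloxy)acetaldehyde; 2 trimethyl 2-phosphonoacrylate
Product: 4 methyl (4R)-4-[(tert-butyldimethylsilyl)oxy]-2-(dimethoxyphosphoryl)-5,5-dimethoxypentanoate, via Michael adduct aldehyde 3 (not isolated)
Conditions: (S)-α,α-diphenylprolinol trimethylsilyl ether (10 mol%), PhCO2H (10 mol%), toluene, 0 °C → rt; then HC(OMe)3, CSA (0.25 equiv), MeOH, 0 °C → rt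
Reagents that add atoms: trimethyl orthoformate, COC(OC)OC
Why: Enamine-catalysed Michael addition of the α-silyloxy aldehyde to the vinyl phosphonate, in which the (E)-enamine is attacked on the face remote from the CPh2OTMS group of the (S)-catalyst so that the future ring carbon C5 should be set as R; the epimerisable aldehyde is masked in the same pot as its dimethyl acetal, and the phosphonate-bearing carbon is an inconsequential mixture of epimers.

Step 2
Reactants: 4 methyl (4R)-4-[(tert-butyldimethylsilyl)oxy]-2-(dimethoxyphosphoryl)-5,5-dimethoxypentanoate; 5 2,2-dimethoxyacetaldehyde (60 wt% in water)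
Product: 6 methyl (2E)-2-{(2R)-2-[(tert-butyldimethylsilyl)oxy]-3,3-dimethoxypropyl}-4,4-dimethoxybut-2-enoate
Conditions: K2CO3, THF/H2O, 0 °C → rt
Reagents that add atoms: none
Why: Horner–Wadsworth–Emmons olefination of the α-substituted phosphonoacetate with the reactive aldehyde 5 under aqueous carbonate conditions; the (E)-enoate, with the acetal carbon trans to the ester and cis to the CH2 branch, is expected as the major isomer and is the geometry the ring closure needs.

Step 3
Reactants: 6 methyl (2E)-2-{(2R)-2-[(tert-butyldimethylsilyl)oxy]-3,3-dimethoxypropyl}-4,4-dimethoxybut-2-enoate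
Product: 7 methyl (2E)-2-{(2R)-2-[(tert-butyldimethylsilyl)oxy]-3-oxopropyl}-4-oxobut-2-enoate
Conditions: TESOTf, 2,4,6-collidine, CH2Cl2, 0 °C; then H2O, rt
Reagents that add atoms: water, O
Why: Acetal cleavage through collidinium salts under nearly neutral conditions should unmask both aldehydes while leaving the secondary TBS ether, the methyl ester, the alkene geometry and the α-silyloxy stereocenter untouched; the dialdehyde is used crude.

Step 4
Reactants: 7 methyl (2E)-2-{(2R)-2-[(tert-butyldimethylsilyl)oxy]-3-oxopropyl}-4-oxobut-2-enoate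
Product: 8 methyl (3R,4R,5R)-5-[(tert-butyldimethylsilyl)oxy]-3,4-dihydroxycyclohex-1-ene-1-carboxylate (methyl 5-O-TBS-shikimate)
Conditions: SmI2 (2.5 equiv), THF, slow addition of 7 at high dilution, −78 → −20 °C, no proton source; then aq. NH4Cl
Reagents that add atoms: none
Why: Divalent samarium transfers one electron to the more easily reduced conjugated C3 aldehyde to give a samarium-bound ketyl, whose C3 adds to the samarium-coordinated C4 aldehyde, and a second electron transfer gives the cyclic samarium diolate that is protonated on work-up; this is the intramolecular pinacol coupling of a 1,6-dialdehyde, the reaction type used to make cyclitols from sugar-derived dialdehydes. The carbocycle closes in a 6-exo-trig mode between the two carbonyl carbons, the (E)-geometry of C1=C2 holding C3 and C6 cis so that the ends can meet. The new C3 and C4 carbinols are expected cis because both oxygens are bridged by oxophilic trivalent samarium in the coupling transition state. The C4 oxygen is expected trans to the existing C5 silyloxy group, which sits pseudo-equatorial and turns away from the samarium-bound oxygen to minimise dipole and steric repulsion, giving the shikimate array. The step needs carbonyl coupling to win over conjugate reduction or reductive aldol of the 4-oxo-enoate: no proton source or HMPA is present, the temperature is low, dilution suppresses dimerisation, and the alternative closures from C1 (four-membered ring) or C2 (5-endo) are geometrically disfavoured.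

Step 5
Reactants: 8 methyl (3R,4R,5R)-5-[(tert-butyldimethylsilyl)oxy]-3,4-dihydroxycyclohex-1-ene-1-carboxylate
Product: 11 methyl (3R,4S,5R)-3-acetoxy-4,5-dihydroxycyclohex-1-ene-1-carboxylate, via cyclic orthoester 9 (not isolated), via silyl ether monoacetate 10 (not isolated)
Conditions: MeC(OMe)3, PPTS (cat.), CH2Cl2, rt; then 48% aq. HF, MeCN, 0 °C → rt
Reagents that add atoms: trimethyl orthoacetate, CC(OC)(OC)OC; water, O
Why: Cyclic orthoester formation across the cis-3,4-diol followed by acid hydrolysis, which by the known kinetic preference for axial ester and equatorial alcohol should open to the pseudo-axial allylic C3 acetate; aqueous HF then cleaves the TBS ether in the same pot under acidic conditions where acetyl migration is slow, and no stereocenter is touched.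

Step 6
Reactants: 11 methyl (3R,4S,5R)-3-acetoxy-4,5-dihydroxycyclohex-1-ene-1-carboxylate; 12 (R)-2-methylbutanoic acid
Product: 13 methyl (3R,4S,5R)-3-acetoxy-4,5-bis{[(2R)-2-methylbutanoyl]oxy}cyclohex-1-ene-1-carboxylate (CNP0132712.1)
Conditions: 12 (3 equiv), DIC (3 equiv), DMAP (0.2 equiv), CH2Cl2, 0 °C → rt
Reagents that add atoms: none
Why: Steglich esterification of both remaining hydroxyls; acylation at 0 °C should outrun acetyl migration, and carbodiimide activation avoids ketene formation so the (R)-centers of the side chains are retained.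

**Compound list**

1 | (tert-butyldimethylsilyloxy)acetaldehyde | O=CCO[Si](C)(C)C(C)(C)C | starting material
2 | trimethyl 2-phosphonoacrylate (methyl 2-(dimethoxyphosphoryl)prop-2-enoate) | C=C(C(=O)OC)P(=O)(OC)OC | starting material
3 | methyl (4R)-4-[(tert-butyldimethylsilyl)oxy]-2-(dimethoxyphosphoryl)-5-oxopentanoate (epimers at C2) | O=C[C@H](O[Si](C)(C)C(C)(C)C)CC(C(=O)OC)P(=O)(OC)OC | intermediate
4 | methyl (4R)-4-[(tert-butyldimethylsilyl)oxy]-2-(dimethoxyphosphoryl)-5,5-dimethoxypentanoate (epimers at C2) | COC(OC)[C@H](O[Si](C)(C)C(C)(C)C)CC(C(=O)OC)P(=O)(OC)OC | intermediate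
5 | 2,2-dimethoxyacetaldehyde (glyoxal mono-dimethyl acetal) | O=CC(OC)OC | starting material
6 | methyl (2E)-2-{(2R)-2-[(tert-butyldimethylsilyl)oxy]-3,3-dimethoxypropyl}-4,4-dimethoxybut-2-enoate | COC(OC)/C=C(\C[C@@H](O[Si](C)(C)C(C)(C)C)C(OC)OC)C(=O)OC | intermediate
7 | methyl (2E)-2-{(2R)-2-[(tert-butyldimethylsilyl)oxy]-3-oxopropyl}-4-oxobut-2-enoate | O=C/C=C(\C[C@@H](O[Si](C)(C)C(C)(C)C)C=O)C(=O)OC | intermediate
8 | methyl (3R,4R,5R)-5-[(tert-butyldimethylsilyl)oxy]-3,4-dihydroxycyclohex-1-ene-1-carboxylate (shikimate configuration; the C4 descriptor reads R because silicon raises the priority of the C5 branch) | O[C@@H]1[C@H](O)C=C(C(=O)OC)C[C@H]1O[Si](C)(C)C(C)(C)C | intermediate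
9 | methyl 5-O-(tert-butyldimethylsilyl)-3,4-O-(1-methoxyethylidene)shikimate (orthoester epimers) | COC1(C)O[C@@H]2[C@H](O1)C=C(C(=O)OC)C[C@H]2O[Si](C)(C)C(C)(C)C | intermediate
10 | methyl (3R,4R,5R)-3-acetoxy-5-[(tert-butyldimethylsilyl)oxy]-4-hydroxycyclohex-1-ene-1-carboxylate | O[C@@H]1[C@H](OC(C)=O)C=C(C(=O)OC)C[C@H]1O[Si](C)(C)C(C)(C)C | intermediate
11 | methyl (3R,4S,5R)-3-acetoxy-4,5-dihydroxycyclohex-1-ene-1-carboxylate (methyl 3-O-acetylshikimate) | O[C@@H]1[C@H](OC(C)=O)C=C(C(=O)OC)C[C@H]1O | intermediate
12 | (R)-2-methylbutanoic acid | CC[C@@H](C)C(=O)O | starting material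
13 | methyl (3R,4S,5R)-3-acetoxy-4,5-bis{[(2R)-2-methylbutanoyl]oxy}cyclohex-1-ene-1-carboxylate | CC[C@@H](C)C(=O)O[C@@H]1[C@H](OC(C)=O)C=C(C(=O)OC)C[C@H]1OC(=O)[C@H](C)CC | target

**Step count.** Total: 6 steps. Longest linear sequence: 6 steps (1 and 2 to 13).

**Steps most likely to fail**

1. Step 4. Electron transfer may be diverted into conjugate reduction or reductive aldol chemistry of the 4-oxo-enoate, or facial control at C4 may be poor.

2. Step 3. The silyl ether may be lost, the center α to the new aldehyde may epimerise, or the deactivated α-silyloxy acetal may cleave incompletely. The fallback sets out from 3, the crude Michael adduct of step 1, and rejoins at 7. The acetalization is omitted and 3 is olefinated directly with an excess of anhydrous 5 under the LiCl/iPr2NEt variant of the Horner–Wadsworth–Emmons reaction (MeCN, 0 °C). These conditions are tolerated by epimerisable aldehydes, and the excess of the more electrophilic 5 should suppress self-condensation. The product would be methyl (2E)-2-{(2R)-2-[(tert-butyldimethylsilyl)oxy]-3-oxopropyl}-4,4-dimethoxybut-2-enoate F1, in which only the easily hydrolysed vinylogous acetal remains. PPTS in wet acetone at rt then gives 7.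

3. Step 5. The orthoester may open unselectively, or the acetyl group may migrate from O3 to O4 during the acidic desilylation. The fallback sets out from 8 and rejoins at 13, installing the C4 ester first. The equatorial C4 hydroxyl of the cis-diol would be acylated under diarylborinic acid catalysis (2-aminoethyl diphenylborinate cat., iPr2NEt, MeCN, 0 °C) with (R)-2-methylbutanoyl chloride F2 (from 12, oxalyl chloride, cat. DMF). This should give methyl 4-O-[(2R)-2-methylbutanoyl]-5-O-(tert-butyldimethylsilyl)shikimate F3. Acetylation of the remaining allylic hydroxyl (Ac2O, pyridine) gives methyl 3-O-acetyl-4-O-[(2R)-2-methylbutanoyl]-5-O-(tert-butyldimethylsilyl)shikimate F4. HF·pyridine in THF removes the silyl group to give methyl 3-O-acetyl-4-O-[(2R)-2-methylbutanoyl]shikimate F5, and esterification of its C5 hydroxyl with 12 under the conditions of step 6 reaches 13.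

**Further compounds**

F1 | step 3 | methyl (2E)-2-{(2R)-2-[(tert-butyldimethylsilyl)oxy]-3-oxopropyl}-4,4-dimethoxybut-2-enoate | COC(OC)/C=C(\C[C@@H](O[Si](C)(C)C(C)(C)C)C=O)C(=O)OC
F2 | step 5 | (R)-2-methylbutanoyl chloride | CC[C@@H](C)C(=O)Cl
F3 | step 5 | methyl 4-O-[(2R)-2-methylbutanoyl]-5-O-(tert-butyldimethylsilyl)shikimate | CC[C@@H](C)C(=O)O[C@@H]1[C@H](O)C=C(C(=O)OC)C[C@H]1O[Si](C)(C)C(C)(C)C
F4 | step 5 | methyl 3-O-acetyl-4-O-[(2R)-2-methylbutanoyl]-5-O-(tert-butyldimethylsilyl)shikimate | CC[C@@H](C)C(=O)O[C@@H]1[C@H](OC(C)=O)C=C(C(=O)OC)C[C@H]1O[Si](C)(C)C(C)(C)C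
F5 | step 5 | methyl 3-O-acetyl-4-O-[(2R)-2-methylbutanoyl]shikimate | CC[C@@H](C)C(=O)O[C@@H]1[C@H](OC(C)=O)C=C(C(=O)OC)C[C@H]1O
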